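The question is how much ring stands after 12 min as the charge of starting material climbs past that of the solid activator, with the solid charge held fixed.

common to all: solid activator 0.450 M; time 12 min
- Friday's: starting material 0.15 M
- Wednesday's: starting material 0.30 M
- Sunday's: starting material 0.60 M
- Tuesday's: starting material 1.2 M

    2 starting material → homo dimer (k1 = 8.2 × 10⁻⁵ L mol⁻¹ s⁻¹)
    solid activator ⇌ activator, rate k2*(cs2 - [activator]) while solid is left; crystals form when [activator] > cs2 (cs2 = 0.11 M, k2 = 0.027 s⁻¹)
    starting material + activator → activated form (k3 = 0.046 L mol⁻¹ s⁻¹)
    activated form → ring (k4 = 0.11 s⁻¹)
    starting material + activated form → open dimer (k5 = 0.022 L mol⁻¹ s⁻¹)

- [ring] at the end for Friday's, Wednesday's, Sunday's, Tuesday's, in this order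
- how the row runs (rises all the way / hardly changes / rises, then falls / falls all the way / falls, then rises)

- a species is counted by the starting material in it: one open dimer or homo dimer counts as two
- for a step with 2 of a species take k times the square, and two of it per event
- given per volume of solution although it is solid: solid activator
- at the start none of the solid activator is in solution
- "hardly changes" means that all values lie within two and a half points (for a concentration: within two and a half percent of the largest)
- run time (Friday's): 12 min

Each activated form takes up one activator, so the first limit is the activator per starting material charged: 3.00 on Friday's and 0.375 on Tuesday's. It passes one between Wednesday's and Sunday's, and from there on the solid activator is the limiting reagent. With the activator near its solubility, starting material falls in a pseudo-first-order way with a half-life of 2.28 min, so the run lasts 5.26 such half-lives, and the limit can be reached.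

But an activated form has two ways to go. It closes to ring, or it meets starting material and gives open dimer, which also costs a second starting material. So the quantity to carry is the closing ratio, the ring constant over the open-dimer constant times the starting material present, a selectivity factor. At the charge it is 4.17 on Tuesday's and 33.3 on Friday's, and it climbs as starting material falls.

This reckoning, by hand, takes the ratio at the charge as a floor. Ring on Tuesday's is then at least 30.2% of the charge, and on Sunday's at least 67.0%. These are 0.402 M on Sunday's and 0.363 M on Tuesday's. Sunday's floor stands higher than the 0.30 M charged on Wednesday's, so the reckoning commits to a row that climbs as far as Sunday's. Both figures are floors, with the charge of 0.450 M of solid activator as their ceiling, so the reckoning commits to no order between Sunday's and Tuesday's.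

The forecast gives 0.137 M, 0.268 M, 0.415 M and 0.381 M, a row that rises, then falls, on the ground that “more of the limited activated form is lost to the open dimer because the starting material stays high”.

The flask gives 0.139 M, 0.267 M, 0.414 M and 0.382 M, a row that rises, then falls, turning at 0.64 M.

Tuesday's flask ends with 31.8% of its charge as ring, more than the floor of 30.2%, and with 51.2% of its starting material left, and its open dimer, counted as two, gives 5.58 turns to ring per turn to open dimer, more than the closing ratio of 4.17 at the charge and less than the 8.15 at the starting material left. On Friday's flask at 1.66 min the activated form goes to ring faster than to open dimer by a factor of 45, more than the closing ratio at that flask's charge, which is 33.3.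

All constants come from no measurement; the run is a simulation.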